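All runs stem from a simulated flask with constants of no real substance; the scatter is artificial.

Open intermediate stands higher than target at the last reading of both earlier runs, 39.1% against 21.5% in oak and 26.7% against 11.8% in cedar, and two of us disputed what this means for the new flasks, east and west.

| flask | starting material | partner | temperature | remark | time |
|---|---|---|---|---|---|
| oak | 0.35 M | 1.5 equiv | 25 °C | run made earlier |  |
| cedar | 0.55 M | 1.5 equiv | 36 °C | run made earlier |  |
| east | 0.25 M | 1.50 equiv | 20 °C |  | 3.0 d |
| west | 0.25 M | 1.50 equiv | 40 °C |  | 3.0 d |

oak run (percent of the starting material charged)

| time / d | target / % | open intermediate / % | over-reaction product / % | starting material / % |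
|---|---|---|---|---|
| 0.833 | 23.4 | 69.6 | 5.0 | 0 |
| 1.67 | 27.8 | 51.0 | 18.2 | 1.5 |
| 2.50 | 23.2 | 43.0 | 34.2 | 0 |
| 3.00 | 21.5 | 39.1 | 40.2 | 0.8 |

cedar run (percent of the starting material charged)

| time / h | target / % | open intermediate / % | over-reaction product / % | starting material / % |
|---|---|---|---|---|
| 5.00 | 28.1 | 65.1 | 6.9 | 0.1 |
| 12.0 | 28.6 | 44.4 | 27.4 | 0.3 |
| 25.0 | 14.9 | 29.6 | 56.1 | 0.5 |
| 30.0 | 11.8 | 26.7 | 60.2 | 0 |

(scatter of a reading: 1 percentage point)

- which of these there is most of at the end, counted by the starting material in it, east (open intermediate / starting material / target / over-reaction product)
- which of these there is most of at the end, counted by the starting material in it, west (open intermediate / starting material / target / over-reaction product)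
- amount of the one of these that there is most of at the end, in percent of the starting material charged, east
- amount of the one of these that there is most of at the end, in percent of the starting material charged, west

- steps thought possible: starting material -> open intermediate; partner -> second intermediate; open intermediate + second intermediate <-> target; 2 second intermediate -> homo product; target -> over-reaction product

My view is that target in a hot flask is a narrow passage, so over-reaction product is gained at a rate proportional to open intermediate times free second intermediate. Starting material is the limiting reagent and each unit that has passed open intermediate holds one second intermediate, so once the opening is over, and homo product aside, the free fraction of the charge is the excess 0.5 plus the open intermediate still standing. Dividing the gain from the second to the last reading by the mean of that product reads 0.386 d⁻¹ in oak and 1.44 d⁻¹ in cedar. Scaling each by its starting concentration and carrying the growth per degree on to 40 °C gives 0.894 d⁻¹ for west, and this is the leak constant, the daily gain of over-reaction product per unit of open intermediate times free fraction. Open intermediate I then falls so that I/(0.5+I) shrinks as exp(−0.5·leak·time), which from a full charge leaves 10.6% in west at 3.0 d, so my west figure is 89.4%, with target counted in it. Oak's target was still rising early, from 23.4% to 27.8%, so I take no number of my own for the colder east.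

The other reads the drain as a rate constant on target itself, “Over-reaction is first order in target”, with open intermediate and target near equilibrium, and the forecast is that side's: open intermediate at 57% in east, over-reaction product at 72% in west.

West gives over-reaction product at 83.8%, 12 percentage points above the forecast, with open intermediate at 14.4% against the 10.6% I reckoned, while east gives open intermediate at 59.6%, so east is the forecast's region, its number standing within the margin.

    starting material → open intermediate (k = 0.00240 min⁻¹, Ea = 103 kJ mol⁻¹)
    partner → second intermediate (k = 0.00110 min⁻¹, Ea = 106 kJ mol⁻¹)
    open intermediate + second intermediate ⇌ target (K = 3.70 L mol⁻¹, k = 6.90 × 10⁻⁴ L mol⁻¹ min⁻¹, Ea = 88.0 kJ mol⁻¹, ΔH = −33.0 kJ mol⁻¹)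
    2 second intermediate → homo product (k = 1.20 × 10⁻⁵ L mol⁻¹ min⁻¹, Ea = 86.0 kJ mol⁻¹)
    target → over-reaction product (k = 2.30 × 10⁻⁴ min⁻¹, Ea = 94.0 kJ mol⁻¹)
    (constants at 20 °C)

In west the partner stood at 0% by 1.50 d, and from then to 3.00 d target went on to over-reaction product while target fell from 5.37% to 1.84% and open intermediate from 29.4% to 14.4%, the leak constant taken over that stretch with the free second intermediate that stood in west being 0.953 d⁻¹ against the 0.894 d⁻¹ reckoned beforehand. The oak charge taken to 40 °C, at 0.35 M in place of 0.25 M, has a leak of 1.25 d⁻¹, which by the same law leaves 5.67% of open intermediate, 4.9 points under my reckoning for west, and that flask stands at 88.9% of over-reaction product, 5.2 points above west.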